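The upper ring C is disconnected at O1–C2 and C4a–C4, which reveals resorcinol as a 1,3-C,O-dinucleophile and a trans-epoxy aldehyde whose three carbons (C2–C4) already hang on C6 of the lower flavan. C4 is benzylic to ring A of the lower unit (para to its pyran oxygen, ortho to its 7-oxygen), so the strained epoxide should open there under mere hydrogen-bond activation: resorcinol forms C4a–C4 with inversion and its ortho hydroxyl then closes O1–C2 as a hemiacetal. The 2,3-cis aryl groups of both units are installed by hydroxyl-directed aryl transfer from a boronic acid to the lactols.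

Key step: step 9

Remark: lactols are drawn without configuration at the anomeric carbon; C-4 of the upper unit has the descriptor S while O-7 of the lower unit carries benzyl and R in the target, with no change in geometry.

Step 1
Reactants: 1 resorcinol; 2 acrylic acid
Product: 3 7-hydroxychroman-2-one
Conditions: Amberlyst-15, toluene, reflux (Dean–Stark)
Reagents that add atoms: none
Why: An acid-catalysed Friedel–Crafts hydroarylation of the acrylic acid at C-4 of resorcinol (ortho to one hydroxyl, para to the other) combined with lactonisation onto the ortho hydroxyl should give the dihydrocoumarin; no stereocentre is formed.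

Step 2
Reactants: 3 7-hydroxychroman-2-one
Product: 4 7-(benzyloxy)chroman-2-one
Conditions: BnBr, K2CO3, dry acetone, reflux
Reagents that add atoms: benzyl bromide, BrCc1ccccc1
Why: Williamson etherification of the only phenol; the mild base in dry acetone should leave the aryl lactone closed.

Step 3
Reactants: 4 7-(benzyloxy)chroman-2-one
Product: 5 7-(benzyloxy)chroman-2-ol
Conditions: iBu2AlH, CH2Cl2, −78 °C; aqueous potassium sodium tartrate
Reagents that add atoms: none
Why: Partial reduction of the lactone by iBu2AlH stops at the aluminium hemiacetal at −78 °C and should give the lactol on work-up; the anomeric centre forms as a mixture and is removed in step 5.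

Step 4
Reactants: 5 7-(benzyloxy)chroman-2-ol
Product: 7 (3S)-7-(benzyloxy)chromane-2,3-diol, via anilinooxy lactol 6 (not isolated)
Conditions: D-proline (20 mol%), PhNO, CHCl3, 4 °C; then Zn, AcOH, EtOH, rt
Reagents that add atoms: nitrosobenzene, O=Nc1ccccc1
Why: Proline-catalysed α-aminoxylation (enamine nitroso-aldol reaction) of the ring-opened aldehyde form of 5, in which D-proline delivers oxygen to the enamine face that gives the 3S centre, followed by reductive N–O cleavage with zinc; the product rests as its cyclic hemiacetal, which should protect the α-oxy aldehyde from racemisation.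

Step 5
Reactants: 7 (3S)-7-(benzyloxy)chromane-2,3-diol; 8 [3,4-bis(benzyloxy)phenyl]boronic acid
Product: 9 (2S,3S)-7-(benzyloxy)-2-[3,4-bis(benzyloxy)phenyl]chroman-3-ol
Conditions: BF3·OEt2, CH2Cl2, 4 Å MS, −78 to −20 °C
Reagents that add atoms: none
Why: Petasis-type hydroxyl-directed aryl transfer: BF3 ionises the lactol to the cyclic oxocarbenium ion while the boronic acid is bound as a boronate to O-3, so the aryl group should migrate to C-2 on the face of O-3 and set the 2S centre cis to the 3-hydroxyl.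

Step 6
Reactants: 9 (2S,3S)-7-(benzyloxy)-2-[3,4-bis(benzyloxy)phenyl]chroman-3-ol
Product: 10 (2S,3S)-3,7-bis(benzyloxy)-2-[3,4-bis(benzyloxy)phenyl]chromane
Conditions: NaH, BnBr, Bu4NI (cat.), DMF, 0 °C to rt
Reagents that add atoms: benzyl bromide, BrCc1ccccc1
Why: Williamson etherification of the secondary alcohol, which protects it from the chlorophosphorus reagent of step 7; no stereocentre is touched.

Step 7
Reactants: 10 (2S,3S)-3,7-bis(benzyloxy)-2-[3,4-bis(benzyloxy)phenyl]chromane; 11 (E)-3-(dimethylamino)prop-2-enal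
Product: 13 (E)-3-[(2S,3S)-3,7-bis(benzyloxy)-2-[3,4-bis(benzyloxy)phenyl]chroman-6-yl]prop-2-enal, via iminium chloride 12 (not isolated)
Conditions: POCl3, CH2Cl2, 0 °C to rt; then aq. NaOAc
Reagents that add atoms: water, O
Why: Vinylogous Vilsmeier–Haack formylation: the chlorovinyl iminium salt from 11 and POCl3 should attack C-6 of ring A (para to the pyran oxygen, ortho to the benzyloxy group; C-8 between two oxygens is hindered and ring B is less activated), and hydrolysis of 12 should give the E-enal.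

Step 8
Reactants: 13 (E)-3-[(2S,3S)-3,7-bis(benzyloxy)-2-[3,4-bis(benzyloxy)phenyl]chroman-6-yl]prop-2-enal
Product: 14 (2S,3R)-3-[(2S,3S)-3,7-bis(benzyloxy)-2-[3,4-bis(benzyloxy)phenyl]chroman-6-yl]oxirane-2-carbaldehyde
Conditions: (S)-2-{bis[3,5-bis(trifluoromethyl)phenyl](trimethylsilyloxy)methyl}pyrrolidine (10 mol%), 35% aq. H2O2, CH2Cl2, rt
Reagents that add atoms: hydrogen peroxide, OO
Why: Iminium-catalysed nucleophilic epoxidation (conjugate addition of hydrogen peroxide, then enamine ring closure): the (S)-diarylprolinol silyl ether shields one face of the E-iminium ion so that oxygen adds to the Si face of C-β, which should set both centres of the trans-epoxide (2S,3R) under catalyst control, the remote flavan centres having little influence.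

Step 9
Reactants: 14 (2S,3R)-3-[(2S,3S)-3,7-bis(benzyloxy)-2-[3,4-bis(benzyloxy)phenyl]chroman-6-yl]oxirane-2-carbaldehyde; 1 resorcinol
Product: 16 (3S,4S)-4-[(2S,3S)-3,7-bis(benzyloxy)-2-[3,4-bis(benzyloxy)phenyl]chroman-6-yl]chromane-2,3,7-triol, via hydroxy aldehyde 15 (not isolated)
Conditions: 1 (3 equiv), HFIP (1,1,1,3,3,3-hexafluoropropan-2-ol), 0 °C to rt
Reagents that add atoms: none
Why: Hydrogen bonding from HFIP activates the epoxide, which opens at C-4 because only this carbon is benzylic and pushed by the para pyran oxygen and the ortho benzyloxy group of the lower ring A (C-3 is deactivated by the formyl group); C-4 of resorcinol attacks in a Friedel–Crafts alkylation driven by release of the epoxide strain to give 15, and the phenolic hydroxyl ortho to the new bond then adds to the aldehyde to give lactol 16. The closest known reaction types are the Friedel–Crafts arylation of aryl epoxides by phenols in fluorinated alcohols and the acid-mediated annulation of phenols with cinnamic acids to 4-aryl-dihydrocoumarins. Ring C is closed by a 6-exo-trig hemiacetalisation (O-1 onto C-2). C-4 is set by the epoxide stereocentre: backside attack on the hydrogen-bonded epoxide (a tight ion pair at the latest) inverts C-4 and places the new aryl group trans to the C-3 oxygen, which keeps its configuration, while C-2 forms as an anomeric mixture that step 10 erases. The step needs C- over O-alkylation of resorcinol at C-4/C-6 and not C-2, secured by the fluorinated solvent, the equivalence of C-4 and C-6 and the hindrance of C-2; it also needs epoxide opening to outrun reaction at the aldehyde, secured by the donor-activated benzylic carbon that opens without added acid, and excess resorcinol suppresses a second alkylation by the product.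

Step 10
Reactants: 16 (3S,4S)-4-[(2S,3S)-3,7-bis(benzyloxy)-2-[3,4-bis(benzyloxy)phenyl]chroman-6-yl]chromane-2,3,7-triol; 8 [3,4-bis(benzyloxy)phenyl]boronic acid
Product: 17 (2S,3S,4S)-2-[3,4-bis(benzyloxy)phenyl]-4-[(2S,3S)-3,7-bis(benzyloxy)-2-[3,4-bis(benzyloxy)phenyl]chroman-6-yl]chromane-3,7-diol
Conditions: 8 (2 equiv), BF3·OEt2, CH2Cl2, 4 Å MS, −78 to −20 °C
Reagents that add atoms: none
Why: Petasis-type hydroxyl-directed aryl transfer as in step 5: the aryl group should migrate from the O-3-bound boronate to C-2 of the oxocarbenium ion on the face of O-3, which is also the face opposite the C-4 aryl group, so that the 2S centre is set 2,3-cis and 2,4-trans.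

Step 11
Reactants: 17 (2S,3S,4S)-2-[3,4-bis(benzyloxy)phenyl]-4-[(2S,3S)-3,7-bis(benzyloxy)-2-[3,4-bis(benzyloxy)phenyl]chroman-6-yl]chromane-3,7-diol
Product: 18 (2S,3S,4R)-2-(3,4-dihydroxyphenyl)-4-[(2S,3S)-2-(3,4-dihydroxyphenyl)-3,7-dihydroxychroman-6-yl]chromane-3,7-diol
Conditions: H2 (1 atm), Pd(OH)2/C, THF/MeOH, rt
Reagents that add atoms: none
Why: Hydrogenolysis of the six benzyl ethers under neutral conditions should free all phenols and the 3-hydroxyl of the lower unit without cleaving the ring C–O bonds or touching any stereocentre.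

Compound list
1 | resorcinol | Oc1cccc(O)c1 | starting material
2 | acrylic acid | OC(=O)C=C | starting material
3 | 7-hydroxychroman-2-one | O=C1CCc2ccc(O)cc2O1 | intermediate
4 | 7-(benzyloxy)chroman-2-one | O=C1CCc2ccc(OCc3ccccc3)cc2O1 | intermediate
5 | 7-(benzyloxy)chroman-2-ol | OC1CCc2ccc(OCc3ccccc3)cc2O1 | intermediate
6 | (3S)-3-(anilinooxy)-7-(benzyloxy)chroman-2-ol | C(c1ccccc1)Oc1ccc2c(c1)OC(O)[C@@H](ONc1ccccc1)C2 | intermediate (not isolated)
7 | (3S)-7-(benzyloxy)chromane-2,3-diol | C(c1ccccc1)Oc1ccc2c(c1)OC(O)[C@@H](O)C2 | intermediate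
8 | [3,4-bis(benzyloxy)phenyl]boronic acid | OB(O)c1ccc(OCc2ccccc2)c(OCc2ccccc2)c1 | starting material
9 | (2S,3S)-7-(benzyloxy)-2-[3,4-bis(benzyloxy)phenyl]chroman-3-ol | C(c1ccccc1)Oc1ccc2c(c1)O[C@@H](c1ccc(OCc3ccccc3)c(OCc3ccccc3)c1)[C@@H](O)C2 | intermediate
10 | (2S,3S)-3,7-bis(benzyloxy)-2-[3,4-bis(benzyloxy)phenyl]chromane | C(c1ccccc1)Oc1ccc2c(c1)O[C@@H](c1ccc(OCc3ccccc3)c(OCc3ccccc3)c1)[C@@H](OCc1ccccc1)C2 | intermediate
11 | (E)-3-(dimethylamino)prop-2-enal | CN(C)/C=C/C=O | starting material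
12 | (E)-3-[(2S,3S)-3,7-bis(benzyloxy)-2-[3,4-bis(benzyloxy)phenyl]chroman-6-yl]-N,N-dimethylprop-2-en-1-iminium chloride | C[N+](C)=C/C=C/c1cc2c(cc1OCc1ccccc1)O[C@@H](c1ccc(OCc3ccccc3)c(OCc3ccccc3)c1)[C@@H](OCc1ccccc1)C2.[Cl-] | intermediate (not isolated)
13 | (E)-3-[(2S,3S)-3,7-bis(benzyloxy)-2-[3,4-bis(benzyloxy)phenyl]chroman-6-yl]prop-2-enal | O=C/C=C/c1cc2c(cc1OCc1ccccc1)O[C@@H](c1ccc(OCc3ccccc3)c(OCc3ccccc3)c1)[C@@H](OCc1ccccc1)C2 | intermediate
14 | (2S,3R)-3-[(2S,3S)-3,7-bis(benzyloxy)-2-[3,4-bis(benzyloxy)phenyl]chroman-6-yl]oxirane-2-carbaldehyde (trans-epoxide) | O=C[C@H]1O[C@@H]1c1cc2c(cc1OCc1ccccc1)O[C@@H](c1ccc(OCc3ccccc3)c(OCc3ccccc3)c1)[C@@H](OCc1ccccc1)C2 | intermediate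
15 | (2S,3S)-3-[(2S,3S)-3,7-bis(benzyloxy)-2-[3,4-bis(benzyloxy)phenyl]chroman-6-yl]-3-(2,4-dihydroxyphenyl)-2-hydroxypropanal | O=C[C@@H](O)[C@@H](c1ccc(O)cc1O)c1cc2c(cc1OCc1ccccc1)O[C@@H](c1ccc(OCc3ccccc3)c(OCc3ccccc3)c1)[C@@H](OCc1ccccc1)C2 | intermediate (not isolated)
16 | (3S,4S)-4-[(2S,3S)-3,7-bis(benzyloxy)-2-[3,4-bis(benzyloxy)phenyl]chroman-6-yl]chromane-2,3,7-triol (3,4-trans; both C-2 anomers) | Oc1ccc2c(c1)OC(O)[C@@H](O)[C@@H]2c1cc2c(cc1OCc1ccccc1)O[C@@H](c1ccc(OCc3ccccc3)c(OCc3ccccc3)c1)[C@@H](OCc1ccccc1)C2 | intermediate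
17 | (2S,3S,4S)-2-[3,4-bis(benzyloxy)phenyl]-4-[(2S,3S)-3,7-bis(benzyloxy)-2-[3,4-bis(benzyloxy)phenyl]chroman-6-yl]chromane-3,7-diol (2,3-cis-3,4-trans) | Oc1ccc2c(c1)O[C@@H](c1ccc(OCc3ccccc3)c(OCc3ccccc3)c1)[C@@H](O)[C@@H]2c1cc2c(cc1OCc1ccccc1)O[C@@H](c1ccc(OCc3ccccc3)c(OCc3ccccc3)c1)[C@@H](OCc1ccccc1)C2 | intermediate
18 | (2S,3S,4R)-2-(3,4-dihydroxyphenyl)-4-[(2S,3S)-2-(3,4-dihydroxyphenyl)-3,7-dihydroxychroman-6-yl]chromane-3,7-diol (CNP0187520.4) | Oc1ccc2c(c1)O[C@@H](c1ccc(O)c(O)c1)[C@@H](O)[C@@H]2c1cc2c(cc1O)O[C@@H](c1ccc(O)c(O)c1)[C@@H](O)C2 | target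

Total step count: 11
Longest linear sequence: 11 steps (from 1 and 2 to 18; 8 and 11 are purchased)

Steps most likely to fail

Step 9. The epoxide may ionise fully to a quinone-methide-like cation before resorcinol arrives. That would allow a Meinwald-type hydride or formyl shift and erode the inversion at C-4, and the free formyl group may condense with resorcinol. The fallback moves the electrophile to the ester level. It sets out from 14, which would be oxidised (Pinnick oxidation with NaClO2, NaH2PO4 and 2-methyl-2-butene, then TMSCHN2) to methyl (2S,3R)-3-[(2S,3S)-3,7-bis(benzyloxy)-2-[3,4-bis(benzyloxy)phenyl]chroman-6-yl]oxirane-2-carboxylate F1. With 1 and BF3·OEt2 in CH2Cl2 (−78 to 0 °C) the glycidic ester should undergo the same Friedel–Crafts opening, now followed by irreversible lactonisation, to give (3S,4S)-3,7-dihydroxy-4-[(2S,3S)-3,7-bis(benzyloxy)-2-[3,4-bis(benzyloxy)phenyl]chroman-6-yl]chroman-2-one F2. Reduction with iBu2AlH as in step 3 would come back to the route at 16.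

Step 10. Aryl transfer may be too slow for this hindered lactol. The oxocarbenium ion could then be captured by the nucleophilic A rings of another molecule or by the neighbouring 7-benzyloxy oxygen of the lower unit, or could isomerise by hydride shift to the 3-ketone; facial selectivity could also fall. The fallback avoids a cation at C-2 and sets out from 16. Fétizon oxidation (Ag2CO3 on Celite, toluene, reflux) would give the lactone already described as F2. Addition of the aryllithium made from 4-bromo-1,2-bis(benzyloxy)benzene and n-BuLi (THF, −78 °C) would open it to (2S,3S)-1-[3,4-bis(benzyloxy)phenyl]-3-[(2S,3S)-3,7-bis(benzyloxy)-2-[3,4-bis(benzyloxy)phenyl]chroman-6-yl]-3-(2,4-dihydroxyphenyl)-2-hydroxypropan-1-one F3. Chelation-controlled reduction with Zn(BH4)2 (Et2O, 0 °C) should give the anti-diol (1R,2S,3S)-1-[3,4-bis(benzyloxy)phenyl]-3-[(2S,3S)-3,7-bis(benzyloxy)-2-[3,4-bis(benzyloxy)phenyl]chroman-6-yl]-3-(2,4-dihydroxyphenyl)propane-1,2-diol F4. Mitsunobu cyclisation (PPh3, diisopropyl azodicarboxylate, THF, 0 °C), in which the ortho phenol displaces the activated benzylic hydroxyl with inversion, should then close the 2,3-cis ring and come back to the route at 17.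

Step 8. The very electron-rich enal may form a poorly electrophilic iminium ion, so conversion could stall, and the donor-substituted epoxide may open during the reaction or on isolation. The fallback uses an allylic alcohol and sets out from 13. Luche reduction (NaBH4, CeCl3·7H2O, MeOH, 0 °C) would give (E)-3-[(2S,3S)-3,7-bis(benzyloxy)-2-[3,4-bis(benzyloxy)phenyl]chroman-6-yl]prop-2-en-1-ol F5. Sharpless asymmetric epoxidation (Ti(OiPr)4, D-(−)-diethyl tartrate, tBuOOH, 4 Å MS, CH2Cl2, −20 °C) should give [(2R,3R)-3-[(2S,3S)-3,7-bis(benzyloxy)-2-[3,4-bis(benzyloxy)phenyl]chroman-6-yl]oxiran-2-yl]methanol F6. Oxidation with Dess–Martin periodinane buffered with NaHCO3 would come back to the route at 14.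

Further compounds
F1 | step 9 | methyl (2S,3R)-3-[(2S,3S)-3,7-bis(benzyloxy)-2-[3,4-bis(benzyloxy)phenyl]chroman-6-yl]oxirane-2-carboxylate | COC(=O)[C@H]1O[C@@H]1c1cc2c(cc1OCc1ccccc1)O[C@@H](c1ccc(OCc3ccccc3)c(OCc3ccccc3)c1)[C@@H](OCc1ccccc1)C2
F2 | step 9 | (3S,4S)-3,7-dihydroxy-4-[(2S,3S)-3,7-bis(benzyloxy)-2-[3,4-bis(benzyloxy)phenyl]chroman-6-yl]chroman-2-one | Oc1ccc2c(c1)OC(=O)[C@@H](O)[C@@H]2c1cc2c(cc1OCc1ccccc1)O[C@@H](c1ccc(OCc3ccccc3)c(OCc3ccccc3)c1)[C@@H](OCc1ccccc1)C2
F3 | step 10 | (2S,3S)-1-[3,4-bis(benzyloxy)phenyl]-3-[(2S,3S)-3,7-bis(benzyloxy)-2-[3,4-bis(benzyloxy)phenyl]chroman-6-yl]-3-(2,4-dihydroxyphenyl)-2-hydroxypropan-1-one | O=C(c1ccc(OCc3ccccc3)c(OCc3ccccc3)c1)[C@@H](O)[C@@H](c1ccc(O)cc1O)c1cc2c(cc1OCc1ccccc1)O[C@@H](c1ccc(OCc3ccccc3)c(OCc3ccccc3)c1)[C@@H](OCc1ccccc1)C2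
F4 | step 10 | (1R,2S,3S)-1-[3,4-bis(benzyloxy)phenyl]-3-[(2S,3S)-3,7-bis(benzyloxy)-2-[3,4-bis(benzyloxy)phenyl]chroman-6-yl]-3-(2,4-dihydroxyphenyl)propane-1,2-diol | O[C@H](c1ccc(OCc3ccccc3)c(OCc3ccccc3)c1)[C@@H](O)[C@@H](c1ccc(O)cc1O)c1cc2c(cc1OCc1ccccc1)O[C@@H](c1ccc(OCc3ccccc3)c(OCc3ccccc3)c1)[C@@H](OCc1ccccc1)C2
F5 | step 8 | (E)-3-[(2S,3S)-3,7-bis(benzyloxy)-2-[3,4-bis(benzyloxy)phenyl]chroman-6-yl]prop-2-en-1-ol | OC/C=C/c1cc2c(cc1OCc1ccccc1)O[C@@H](c1ccc(OCc3ccccc3)c(OCc3ccccc3)c1)[C@@H](OCc1ccccc1)C2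
F6 | step 8 | [(2R,3R)-3-[(2S,3S)-3,7-bis(benzyloxy)-2-[3,4-bis(benzyloxy)phenyl]chroman-6-yl]oxiran-2-yl]methanol | OC[C@H]1O[C@@H]1c1cc2c(cc1OCc1ccccc1)O[C@@H](c1ccc(OCc3ccccc3)c(OCc3ccccc3)c1)[C@@H](OCc1ccccc1)C2
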